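## Retrosynthetic overview

1. Target (germacrane locants: carbocycle C1–C10, lactone carbons C11–C13 on C7, lactone oxygen on C6) ⇐ acetylation and desilylation ⇐ C9 carbinol ⇐ Ni/Cr-mediated vinyl iodide–aldehyde closure of C9–C10 in a seco iodo-aldehyde; the ten-membered carbocycle is formed last.
2. Enabling feature: C9 is an allylic carbinol carbon bonded directly to the vinylic C10 of the Z C1=C10 alkene and flanked by the oxygenated C8. C9–C10 is therefore the retron of a vinylmetal–aldehyde addition, which also delivers O9 free and distinct from the already angeloylated O8. The trans-fused five-membered lactone (O–C6–C7–C11–C12) and the two ring alkenes fold the chain.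
3. Seco aldehyde ⇐ Stork–Zhao iodo-olefination (C1=C10), CBS reduction (C3) and a Wittig reaction (C4=C5) that opens a pyranose lactol. C1–C5 of L-arabinose become C5–C9; sugar C2, C3, C4 become C6, C7, C8.
4. The lactone is built first on the pyranoside template: trans-diaxial malonate opening of a 2,3-anhydro-L-ribopyranoside sets C7, the liberated O2 (O6 of the target) closes the γ-lactone, and decarboxylative methylenation adds C13. The angelate is placed on O4 (O8) while the rigid bicycle rules out lactone migration.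
5. Ring order: pyranose template (from the sugar) → γ-lactone → template ring cleaved (Wittig) → ten-membered carbocycle.

Key step: step 20

Remark: germacrane locants are used throughout; in these the target is 3S,6R,7S,8R,9S with 1(10)Z and 4E double bonds, as read from the SMILES.

## Route

Step 1
Reactants: 1 4-methoxybenzyl alcohol; 2 methyl acrylate
Product: 3 methyl 3-[(4-methoxybenzyl)oxy]propanoate
Conditions: NaH (0.05 equiv), THF, 0 °C to rt
Reagents that add atoms: none
Why: base-catalysed oxa-Michael addition of the benzylic alkoxide to the acrylate, a standard entry to 3-alkoxypropanoates.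

Step 2
Reactants: 3 methyl 3-[(4-methoxybenzyl)oxy]propanoate; 4 ethyltriphenylphosphonium bromide
Product: 6 1-[(4-methoxybenzyl)oxy]-4-(triphenylphosphoranylidene)pentan-3-one, via ethylidene(triphenyl)phosphorane 5 (not isolated)
Conditions: 4 (2.1 equiv), n-BuLi (2.1 equiv), THF, 0 °C; then 3 (1 equiv), 0 °C to rt
Reagents that add atoms: none
Why: C-acylation of the non-stabilised ylide by the ester, with proton loss to the second equivalent of ylide, should give the stabilised acyl ylide (ylide acylation).

Step 3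
Reactants: 7 L-arabinose
Product: 8 allyl β-L-arabinopyranoside
Conditions: allyl alcohol (solvent), TsOH·H2O (cat.), 70 °C; crystallisation
Reagents that add atoms: allyl alcohol, C=CCO
Why: Fischer glycosidation under thermodynamic control should favour the pyranoside with the axial aglycon (β-L, anomeric effect), which is expected to crystallise as its methyl and benzyl analogues do.

Step 4
Reactants: 8 allyl β-L-arabinopyranoside
Product: 9 allyl 3,4-O-isopropylidene-β-L-arabinopyranoside
Conditions: 2,2-dimethoxypropane, TsOH·H2O (cat.), DMF, rt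
Reagents that add atoms: 2,2-dimethoxypropane, COC(C)(C)OC
Why: acetonide formation is selective for the cis-3,4-diol and leaves only the equatorial 2-OH free.

Step 5
Reactants: 9 allyl 3,4-O-isopropylidene-β-L-arabinopyranoside
Product: 10 allyl 3,4-O-isopropylidene-2-O-(4-toluenesulfonyl)-β-L-arabinopyranoside
Conditions: TsCl, pyridine, 0 °C to rt
Reagents that add atoms: 4-toluenesulfonyl chloride, Cc1ccc(cc1)S(Cl)(=O)=O
Why: sulfonylation of the single free hydroxyl turns O2 into a leaving group.

Step 6
Reactants: 10 allyl 3,4-O-isopropylidene-2-O-(4-toluenesulfonyl)-β-L-arabinopyranoside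
Product: 12 allyl 2,3-anhydro-β-L-ribopyranoside, via allyl 2-O-tosyl-β-L-arabinopyranoside 11 (not isolated)
Conditions: AcOH/H2O (4:1), 50 °C; evaporation; then NaOMe, MeOH, 0 °C to rt
Reagents that add atoms: none
Why: mild acetal hydrolysis and then intramolecular SN2 displacement of the tosylate by the trans 3-alkoxide (inversion at sugar C2) should give the ribo epoxide, the classical route to 2,3-anhydropentopyranosides; the 4-OH is cis to the oxirane and cannot trigger epoxide migration.

Step 7
Reactants: 12 allyl 2,3-anhydro-β-L-ribopyranoside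
Product: 13 allyl 2,3-anhydro-4-O-(4-methoxybenzyl)-β-L-ribopyranoside
Conditions: NaH, 4-methoxybenzyl chloride, Bu4NI (cat.), DMF, 0 °C to rt
Reagents that add atoms: 4-methoxybenzyl chloride, COc1ccc(CCl)cc1
Why: Williamson etherification blocks O4 (O8 of the target) so that only O2 can lactonise in the next steps.

Step 8
Reactants: 13 allyl 2,3-anhydro-4-O-(4-methoxybenzyl)-β-L-ribopyranoside; 14 dimethyl malonate
Product: 15 allyl 3-deoxy-3-C-[carboxy(methoxycarbonyl)methyl]-4-O-(4-methoxybenzyl)-β-L-xylopyranoside 2-lactone (trans-fused γ-lactone onto O2; both epimers at the malonyl carbon)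
Conditions: 14 (4 equiv), NaH (3.5 equiv), DMF, 90 °C; then AcOH
Reagents that add atoms: none
Why: Fürst–Plattner trans-diaxial opening of the 2,3-anhydro-β-ribopyranoside by NaCH(CO2Me)2 at sugar C3 (the oxirane carbon remote from the electron-withdrawing anomeric centre) with inversion sets C7 of the target from the face opposite the oxirane, and after ring flip to the all-equatorial chair the liberated 2-alkoxide closes the trans-fused γ-lactone on one ester group.

Step 9
Reactants: 15 lactone ester
Product: 18 allyl 3-C-(1-carboxyethenyl)-3-deoxy-4-O-(4-methoxybenzyl)-β-L-xylopyranoside 2-lactone, via ring-opened dipotassium malonate 16 (not isolated), via lactone acid 17 (not isolated)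
Conditions: KOH, MeOH/H2O, rt; 2 M HCl to pH 2, 0 °C to rt; then Et2NH, 37% aq. CH2O, NaOAc, AcOH, 90 °C
Reagents that add atoms: formaldehyde, C=O
Why: saponification and acid-induced relactonisation give the α-carboxy lactone, whose Mannich condensation with formaldehyde and diethylamine followed by decarboxylative elimination should install the exocyclic methylene (decarboxylative methylenation of α-carboxy-γ-butyrolactones); the PMB ether keeps O4 out of the relactonisation.

Step 10
Reactants: 18 PMB-protected methylene lactone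
Product: 19 allyl 3-C-(1-carboxyethenyl)-3-deoxy-β-L-xylopyranoside 2-lactone
Conditions: DDQ, CH2Cl2/pH 7 buffer (10:1), 0 °C to rt
Reagents that add atoms: none
Why: oxidative cleavage of the electron-rich PMB ether by DDQ; the allyl acetal and the electron-poor methylene lactone should not react.

Step 11
Reactants: 19 alcohol; 20 angelic acid [(Z)-2-methylbut-2-enoic acid]
Product: 22 allyl 4-O-angeloyl-3-C-(1-carboxyethenyl)-3-deoxy-β-L-xylopyranoside 2-lactone, via mixed anhydride 21 (not isolated)
Conditions: 20 (3 equiv), 2,4,6-trichlorobenzoyl chloride (3 equiv), Et3N (6 equiv), toluene, rt; then 19, 80 °C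
Reagents that add atoms: none
Why: Yamaguchi-type esterification through the mixed anhydride without DMAP, conditions under which angelates keep their Z geometry; the equatorial O4–H is the only hydroxyl and the rigid trans-fused bicycle cannot pass the lactone from O2 to O4.

Step 12
Reactants: 22 allyl glycoside angelate
Product: 24 4-O-angeloyl-3-C-(1-carboxyethenyl)-3-deoxy-L-xylopyranose 2-lactone (anomer mixture), via prop-1-enyl glycoside 23 (not isolated)
Conditions: [Ir(cod)(PMePh2)2]PF6 (3 mol %, activated with H2), THF, rt; then 0.1 M aq. HCl, acetone, rt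
Reagents that add atoms: none
Why: iridium hydride catalysed isomerisation of the allyl acetal to the prop-1-enyl acetal and mild acid hydrolysis of this enol ether should release the lactol without touching lactone or angelate (two-stage removal of an anomeric allyl group).

Step 13
Reactants: 24 lactol; 6 1-[(4-methoxybenzyl)oxy]-4-(triphenylphosphoranylidene)pentan-3-one
Product: 25 (4S,5R)-4-[(1R)-1-(angeloyloxy)-2-hydroxyethyl]-5-[(1E)-5-(4-methoxybenzyloxy)-2-methyl-3-oxopent-1-enyl]-3-methylenedihydrofuran-2(3H)-one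
Conditions: 6 (2 equiv), PhCO2H (0.1 equiv), toluene, 90 °C
Reagents that add atoms: none
Why: Wittig olefination of the open-chain aldehyde tautomer of the lactol with the stabilised α-methyl acyl ylide should give the E trisubstituted enone (C4=C5) and cleaves the pyranose template; C6, C7 and C8 come unchanged from the sugar, and the hindered conjugated angelate is expected to stay on O8 under these neutral conditions.

Step 14
Reactants: 25 hydroxy enone
Product: 26 (4S,5R)-4-[(1R)-1-(angeloyloxy)-2-hydroxyethyl]-5-[(1E,3S)-3-hydroxy-5-(4-methoxybenzyloxy)-2-methylpent-1-enyl]-3-methylenedihydrofuran-2(3H)-one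
Conditions: (R)-2-methyl-CBS-oxazaborolidine (0.5 equiv), BH3·SMe2 (2.5 equiv), THF, −30 °C; then MeOH
Reagents that add atoms: none
Why: Corey–Bakshi–Shibata reduction: with the alkenyl group as the large and the CH2 chain as the small substituent, the R catalyst should deliver hydride to the face that gives the 3S allylic alcohol, with 1,2-selectivity and without reduction of the conjugated esters.

Step 15
Reactants: 26 diol
Product: 27 bis(triethylsilyl) ether of 26 (TES on O3 and on the primary O9)
Conditions: TESCl (3 equiv), imidazole, DMAP (cat.), DMF, 0 °C to rt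
Reagents that add atoms: chlorotriethylsilane, CC[Si](Cl)(CC)CC
Why: silylation of both hydroxyls; the primary TES ether at C9 is the latent aldehyde and the secondary one protects O3 to the end.

Step 16
Reactants: 27 bis-TES ether
Product: 28 (4S,5R)-4-[(1R)-1-(angeloyloxy)-2-(triethylsilyloxy)ethyl]-5-[(1E,3S)-5-hydroxy-2-methyl-3-(triethylsilyloxy)pent-1-enyl]-3-methylenedihydrofuran-2(3H)-one
Conditions: DDQ, CH2Cl2/pH 7 buffer (10:1), 0 °C
Reagents that add atoms: none
Why: DDQ should remove the PMB ether selectively in the presence of silyl ethers, esters and alkenes.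

Step 17
Reactants: 28 primary alcohol
Product: 29 (4S,5R)-4-[(1R)-1-(angeloyloxy)-2-(triethylsilyloxy)ethyl]-5-[(1E,3S)-2-methyl-5-oxo-3-(triethylsilyloxy)pent-1-enyl]-3-methylenedihydrofuran-2(3H)-one
Conditions: Dess–Martin periodinane, NaHCO3, CH2Cl2, 0 °C to rt
Reagents that add atoms: none
Why: Dess–Martin oxidation of the primary alcohol to the β-silyloxy aldehyde under buffered, non-basic conditions that avoid β-elimination.

Step 18
Reactants: 29 aldehyde
Product: 30 (4S,5R)-4-[(1R)-1-(angeloyloxy)-2-(triethylsilyloxy)ethyl]-5-[(1E,3S,5Z)-6-iodo-2-methyl-3-(triethylsilyloxy)hepta-1,5-dienyl]-3-methylenedihydrofuran-2(3H)-one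
Conditions: EtPPh3I, n-BuLi, THF, rt; I2, −78 °C; NaN(SiMe3)2, −78 to −20 °C; then 29, −78 to −30 °C
Reagents that add atoms: ethyltriphenylphosphonium iodide, CC[P+](c1ccccc1)(c1ccccc1)c1ccccc1.[I-]; iodine, II
Why: Stork–Zhao–Wittig olefination with the α-iodo ylide made in situ should give, under kinetic control at low temperature, the Z-configured 2-iodoalk-2-ene (iodine cis to C2), the geometry needed for the Z C1=C10 alkene.

Step 19
Reactants: 30 vinyl iodide
Product: 31 (2R)-2-(angeloyloxy)-2-[(2R,3S)-2-[(1E,3S,5Z)-6-iodo-2-methyl-3-(triethylsilyloxy)hepta-1,5-dienyl]-4-methylene-5-oxotetrahydrofuran-3-yl]acetaldehyde (seco iodo-aldehyde)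
Conditions: (COCl)2, DMSO, CH2Cl2, −78 to −40 °C; Et3N, −78 to 0 °C
Reagents that add atoms: none
Why: Swern conditions oxidise a primary triethylsilyl ether directly to the aldehyde (silyl transfer to chloride at the alkoxysulfonium stage) while the secondary TES ether stays, so that a free C9 hydroxyl next to the angelate never appears.

Step 20
Reactants: 31 seco iodo-aldehyde
Product: 32 (3S,6R,7S,8R,9S)-8-angeloyloxy-9-hydroxy-3-(triethylsilyloxy)germacra-1(10)Z,4E,11(13)-trien-12,6-olide
Conditions: CrCl2 (15 equiv), NiCl2 (0.15 equiv), degassed DMSO, rt, slow addition of 31 to a final 0.003 M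
Reagents that add atoms: none
Why: Zerovalent nickel, formed in situ from NiCl2 and CrCl2, inserts into the C10–iodine bond and hands the alkenyl group with retention to chromium; the resulting Z-alkenylchromium species (trivalent chromium) adds only to the C9 aldehyde, so that the C9–C10 bond, the ten-membered carbocycle and the C9 carbinol arise in one operation while lactone, angelate, silyl ether and exocyclic methylene are left alone. The closest known reaction type is the Nozaki–Hiyama–Kishi macrocyclisation of ω-iodoalkenyl aldehydes to medium and large carbocycles. The ring closes in the 10-exo-trig mode (the aldehyde C=O is exocyclic to the forming ring), helped by the trans-fused γ-lactone at C6–C7, the E C4=C5 and the Z C1=C10 double bonds, which fold the chain and cut down its free rotors. The new stereocentre C9 is controlled by the neighbouring C8 centre: polar Felkin–Anh attack anti to the C8–O(angeloyl) bond in the non-chelating chromium transition state should give the 8,9-anti, 9S alcohol. The step needs chemoselectivity for the aldehyde, retention of the Z geometry and cyclisation over oligomerisation; the hard oxophilic organochromium reagent, the stereoretentive nickel-to-chromium transfer and high dilution with slow addition secure these.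

Step 21
Reactants: 32 macrocyclic C9 alcohol
Product: 33 (3S,6R,7S,8R,9S)-9-acetoxy-8-angeloyloxy-3-(triethylsilyloxy)germacra-1(10)Z,4E,11(13)-trien-12,6-olide
Conditions: Ac2O, pyridine, DMAP (cat.), CH2Cl2, 0 °C
Reagents that add atoms: acetic anhydride, CC(=O)OC(C)=O
Why: acetylation of the single free, newly formed C9 hydroxyl; fast DMAP-catalysed acetyl transfer should outpace migration of the hindered angelate.

Step 22
Reactants: 33 C9 acetate
Product: 34 (3S,6R,7S,8R,9S)-9-acetoxy-8-angeloyloxy-3-hydroxygermacra-1(10)Z,4E,11(13)-trien-12,6-olide (CNP0265116.1)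
Conditions: HF·pyridine, pyridine, THF, 0 °C
Reagents that add atoms: none
Why: buffered HF·pyridine should cleave the secondary allylic TES ether without acyl migration or attack on the methylene lactone.

## Compound list

1 | 4-methoxybenzyl alcohol | COc1ccc(CO)cc1 | starting material
2 | methyl acrylate | C=CC(=O)OC | starting material
3 | methyl 3-[(4-methoxybenzyl)oxy]propanoate | COC(=O)CCOCc1ccc(OC)cc1 | intermediate
4 | ethyltriphenylphosphonium bromide | CC[P+](c1ccccc1)(c1ccccc1)c1ccccc1.[Br-] | starting material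
5 | ethylidene(triphenyl)phosphorane (not isolated) | CC=P(c1ccccc1)(c1ccccc1)c1ccccc1 | intermediate
6 | 1-[(4-methoxybenzyl)oxy]-4-(triphenylphosphoranylidene)pentan-3-one | COc1ccc(COCCC(=O)C(C)=P(c2ccccc2)(c2ccccc2)c2ccccc2)cc1 | intermediate
7 | L-arabinose (aldehydo form drawn) | O=C[C@H](O)[C@@H](O)[C@@H](O)CO | starting material
8 | allyl β-L-arabinopyranoside | C=CCO[C@H]1OC[C@H](O)[C@H](O)[C@H]1O | intermediate
9 | allyl 3,4-O-isopropylidene-β-L-arabinopyranoside | C=CCO[C@H]1OC[C@H](OC2(C)C)[C@H](O2)[C@H]1O | intermediate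
10 | allyl 3,4-O-isopropylidene-2-O-(4-toluenesulfonyl)-β-L-arabinopyranoside | C=CCO[C@H]1OC[C@H](OC2(C)C)[C@H](O2)[C@H]1OS(=O)(=O)c1ccc(C)cc1 | intermediate
11 | allyl 2-O-(4-toluenesulfonyl)-β-L-arabinopyranoside (not isolated) | C=CCO[C@H]1OC[C@H](O)[C@H](O)[C@H]1OS(=O)(=O)c1ccc(C)cc1 | intermediate
12 | allyl 2,3-anhydro-β-L-ribopyranoside | C=CCO[C@H]1OC[C@H](O)[C@@H]2O[C@H]12 | intermediate
13 | allyl 2,3-anhydro-4-O-(4-methoxybenzyl)-β-L-ribopyranoside | C=CCO[C@H]1OC[C@H](OCc2ccc(OC)cc2)[C@@H]2O[C@H]12 | intermediate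
14 | dimethyl malonate | COC(=O)CC(=O)OC | starting material
15 | allyl 3-deoxy-3-C-[carboxy(methoxycarbonyl)methyl]-4-O-(4-methoxybenzyl)-β-L-xylopyranoside 2-lactone (trans-fused; epimers at the malonyl carbon) | C=CCO[C@H]1OC[C@H](OCc2ccc(OC)cc2)[C@H]2C(C(=O)OC)C(=O)O[C@H]12 | intermediate
16 | dipotassium salt of allyl 3-deoxy-3-C-(dicarboxymethyl)-4-O-(4-methoxybenzyl)-β-L-xylopyranoside (ring-opened; not isolated) | C=CCO[C@H]1OC[C@H](OCc2ccc(OC)cc2)[C@@H](C(C(=O)[O-])C(=O)[O-])[C@@H]1O.[K+].[K+] | intermediate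
17 | allyl 3-deoxy-3-C-(dicarboxymethyl)-4-O-(4-methoxybenzyl)-β-L-xylopyranoside 2-lactone (lactone acid; not isolated) | C=CCO[C@H]1OC[C@H](OCc2ccc(OC)cc2)[C@H]2C(C(=O)O)C(=O)O[C@H]12 | intermediate
18 | allyl 3-C-(1-carboxyethenyl)-3-deoxy-4-O-(4-methoxybenzyl)-β-L-xylopyranoside 2-lactone | C=CCO[C@H]1OC[C@H](OCc2ccc(OC)cc2)[C@H]2C(=C)C(=O)O[C@H]12 | intermediate
19 | allyl 3-C-(1-carboxyethenyl)-3-deoxy-β-L-xylopyranoside 2-lactone | C=CCO[C@H]1OC[C@H](O)[C@H]2C(=C)C(=O)O[C@H]12 | intermediate
20 | angelic acid, (Z)-2-methylbut-2-enoic acid | C/C=C(/C)C(=O)O | starting material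
21 | (Z)-2-methylbut-2-enoic 2,4,6-trichlorobenzoic anhydride (not isolated) | C/C=C(/C)C(=O)OC(=O)c1c(Cl)cc(Cl)cc1Cl | intermediate
22 | allyl 4-O-angeloyl-3-C-(1-carboxyethenyl)-3-deoxy-β-L-xylopyranoside 2-lactone | C=CCO[C@H]1OC[C@H](OC(=O)/C(C)=C\C)[C@H]2C(=C)C(=O)O[C@H]12 | intermediate
23 | (E)-prop-1-enyl 4-O-angeloyl-3-C-(1-carboxyethenyl)-3-deoxy-β-L-xylopyranoside 2-lactone (not isolated) | C/C=C/O[C@H]1OC[C@H](OC(=O)/C(C)=C\C)[C@H]2C(=C)C(=O)O[C@H]12 | intermediate
24 | 4-O-angeloyl-3-C-(1-carboxyethenyl)-3-deoxy-L-xylopyranose 2-lactone (anomer mixture) | OC1OC[C@H](OC(=O)/C(C)=C\C)[C@H]2C(=C)C(=O)O[C@H]12 | intermediate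
25 | (4S,5R)-4-[(1R)-1-(angeloyloxy)-2-hydroxyethyl]-5-[(1E)-5-(4-methoxybenzyloxy)-2-methyl-3-oxopent-1-enyl]-3-methylenedihydrofuran-2(3H)-one | C=C1C(=O)O[C@H](/C=C(\C)C(=O)CCOCc2ccc(OC)cc2)[C@H]1[C@@H](OC(=O)/C(C)=C\C)CO | intermediate
26 | (4S,5R)-4-[(1R)-1-(angeloyloxy)-2-hydroxyethyl]-5-[(1E,3S)-3-hydroxy-5-(4-methoxybenzyloxy)-2-methylpent-1-enyl]-3-methylenedihydrofuran-2(3H)-one | C=C1C(=O)O[C@H](/C=C(\C)[C@@H](O)CCOCc2ccc(OC)cc2)[C@H]1[C@@H](OC(=O)/C(C)=C\C)CO | intermediate
27 | bis(triethylsilyl) ether of 26 | C=C1C(=O)O[C@H](/C=C(\C)[C@@H](O[Si](CC)(CC)CC)CCOCc2ccc(OC)cc2)[C@H]1[C@@H](OC(=O)/C(C)=C\C)CO[Si](CC)(CC)CC | intermediate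
28 | (4S,5R)-4-[(1R)-1-(angeloyloxy)-2-(triethylsilyloxy)ethyl]-5-[(1E,3S)-5-hydroxy-2-methyl-3-(triethylsilyloxy)pent-1-enyl]-3-methylenedihydrofuran-2(3H)-one | C=C1C(=O)O[C@H](/C=C(\C)[C@@H](O[Si](CC)(CC)CC)CCO)[C@H]1[C@@H](OC(=O)/C(C)=C\C)CO[Si](CC)(CC)CC | intermediate
29 | (4S,5R)-4-[(1R)-1-(angeloyloxy)-2-(triethylsilyloxy)ethyl]-5-[(1E,3S)-2-methyl-5-oxo-3-(triethylsilyloxy)pent-1-enyl]-3-methylenedihydrofuran-2(3H)-one | C=C1C(=O)O[C@H](/C=C(\C)[C@@H](O[Si](CC)(CC)CC)CC=O)[C@H]1[C@@H](OC(=O)/C(C)=C\C)CO[Si](CC)(CC)CC | intermediate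
30 | (4S,5R)-4-[(1R)-1-(angeloyloxy)-2-(triethylsilyloxy)ethyl]-5-[(1E,3S,5Z)-6-iodo-2-methyl-3-(triethylsilyloxy)hepta-1,5-dienyl]-3-methylenedihydrofuran-2(3H)-one | C=C1C(=O)O[C@H](/C=C(\C)[C@@H](O[Si](CC)(CC)CC)C/C=C(/C)I)[C@H]1[C@@H](OC(=O)/C(C)=C\C)CO[Si](CC)(CC)CC | intermediate
31 | seco iodo-aldehyde, (2R)-2-(angeloyloxy)-2-[(2R,3S)-2-[(1E,3S,5Z)-6-iodo-2-methyl-3-(triethylsilyloxy)hepta-1,5-dienyl]-4-methylene-5-oxotetrahydrofuran-3-yl]acetaldehyde | C=C1C(=O)O[C@H](/C=C(\C)[C@@H](O[Si](CC)(CC)CC)C/C=C(/C)I)[C@H]1[C@@H](OC(=O)/C(C)=C\C)C=O | intermediate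
32 | (3S,6R,7S,8R,9S)-8-angeloyloxy-9-hydroxy-3-(triethylsilyloxy)germacra-1(10)Z,4E,11(13)-trien-12,6-olide | C=C1C(=O)O[C@@H]2/C=C(\C)[C@@H](O[Si](CC)(CC)CC)C/C=C(/C)[C@H](O)[C@H](OC(=O)/C(C)=C\C)[C@@H]12 | intermediate
33 | (3S,6R,7S,8R,9S)-9-acetoxy-8-angeloyloxy-3-(triethylsilyloxy)germacra-1(10)Z,4E,11(13)-trien-12,6-olide | C=C1C(=O)O[C@@H]2/C=C(\C)[C@@H](O[Si](CC)(CC)CC)C/C=C(/C)[C@H](OC(C)=O)[C@H](OC(=O)/C(C)=C\C)[C@@H]12 | intermediate
34 | (3S,6R,7S,8R,9S)-9-acetoxy-8-angeloyloxy-3-hydroxygermacra-1(10)Z,4E,11(13)-trien-12,6-olide | C=C1C(=O)O[C@@H]2/C=C(\C)[C@@H](O)C/C=C(/C)[C@H](OC(C)=O)[C@H](OC(=O)/C(C)=C\C)[C@@H]12 | target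

## Step count and risks

Total step count: 22 (steps 1–2 make ylide 6; steps 3–22 are the main line).
Longest linear sequence: 20 steps (steps 3 to 22, from L-arabinose 7).

Steps most likely to fail:

1. Step 20 (ring closure). The process at risk is poor facial selectivity in the addition to the C9 aldehyde inside the strained ten-membered transition state, beside intermolecular coupling and reduction of the carbon–iodine bond. The fallback sets out from 31 and comes back at 32. The cyclisation is run as described, and the mixture of 32 and its C9 epimer F1 is oxidised with Dess–Martin periodinane to the macrocyclic enone F2. The C9 centre is then set by reagent control: (S)-2-methyl-CBS-oxazaborolidine with catecholborane at −78 °C, for a ketone flanked by the alkenyl C10 (large) and the sp3 C8 (small), should give the 9S alcohol 32.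

2. Step 13 (Wittig opening of the lactol). The processes at risk are re-closure of the liberated C9 hydroxyl onto the new enone by conjugate addition, slow olefination of the lactol, attack of the ylide on the methylene lactone, and drift of the angeloyl group to O9. The fallback sets out from 24 and comes back at 27; it accepts the conjugate addition and uses it as protection. Heating 24 with 6 until the Wittig product has fully cyclised gives the C-glycosidic ketone F3. TESOTf and Et3N (CH2Cl2, −78 to 0 °C) then open the tetrahydropyran by β-elimination of the ring oxygen from the silyl enol ether and trap it as the silyl ether, giving the 9-O-TES enone F4. CBS reduction as in step 14 gives the 3S alcohol F5, and silylation of O3 (TESCl, imidazole) returns to 27.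

3. Step 8 (epoxide opening and lactonisation). The processes at risk are slow or misdirected (sugar C2) attack of the bulky malonate anion on the oxirane, elimination to an allylic alcohol, and incomplete lactonisation. The fallback sets out from 13 and comes back at 18. LiC≡COEt with BF3·OEt2 (THF, −78 °C), a slim two-carbon nucleophile, opens the oxirane at sugar C3 to the ynol ether alcohol F6. TsOH in wet CH2Cl2 hydrates the ynol ether through the neighbouring hydroxyl and gives the α-unsubstituted trans-fused lactone F7. LiN(i-Pr)2 and then dimethyl(methylene)ammonium iodide give the Mannich base F8; quaternisation with MeI to the ammonium iodide F9 and NaHCO3-induced elimination return to 18.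

## Further compounds

F1 | step 20 | C9 epimer of 32 (9R alcohol) | C=C1C(=O)O[C@@H]2/C=C(\C)[C@@H](O[Si](CC)(CC)CC)C/C=C(/C)[C@@H](O)[C@H](OC(=O)/C(C)=C\C)[C@@H]12
F2 | step 20 | macrocyclic C9 ketone (8-angeloyloxy-9-oxo-3-triethylsilyloxy germacranolide) | C=C1C(=O)O[C@@H]2/C=C(\C)[C@@H](O[Si](CC)(CC)CC)C/C=C(/C)C(=O)[C@H](OC(=O)/C(C)=C\C)[C@@H]12
F3 | step 13 | cyclised C-glycosidic ketone (tetrahydropyran from addition of O9 to C5; mixture at C4 and C5) | CC(C(=O)CCOCc1ccc(OC)cc1)C1OC[C@H](OC(=O)/C(C)=C\C)[C@H]2C(=C)C(=O)O[C@H]12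
F4 | step 13 | 9-O-triethylsilyl ether of enone 25 | C=C1C(=O)O[C@H](/C=C(\C)C(=O)CCOCc2ccc(OC)cc2)[C@H]1[C@@H](OC(=O)/C(C)=C\C)CO[Si](CC)(CC)CC
F5 | step 13 | 9-O-triethylsilyl ether of diol 26 (3S alcohol) | C=C1C(=O)O[C@H](/C=C(\C)[C@@H](O)CCOCc2ccc(OC)cc2)[C@H]1[C@@H](OC(=O)/C(C)=C\C)CO[Si](CC)(CC)CC
F6 | step 8 | allyl 3-deoxy-3-C-(ethoxyethynyl)-4-O-(4-methoxybenzyl)-β-L-xylopyranoside | C=CCO[C@H]1OC[C@H](OCc2ccc(OC)cc2)[C@@H](C#COCC)[C@@H]1O
F7 | step 8 | allyl 3-C-(carboxymethyl)-3-deoxy-4-O-(4-methoxybenzyl)-β-L-xylopyranoside 2-lactone | C=CCO[C@H]1OC[C@H](OCc2ccc(OC)cc2)[C@H]2CC(=O)O[C@H]12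
F8 | step 8 | α-(dimethylaminomethyl) derivative of lactone F7 | C=CCO[C@H]1OC[C@H](OCc2ccc(OC)cc2)[C@H]2C(CN(C)C)C(=O)O[C@H]12
F9 | step 8 | α-(trimethylammoniomethyl) lactone iodide | C=CCO[C@H]1OC[C@H](OCc2ccc(OC)cc2)[C@H]2C(C[N+](C)(C)C)C(=O)O[C@H]12.[I-]
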